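The earlier runs and the new flask are simulated with made-up constants, and the scatter is random.

At late times the gamma run shows little drift: its bis adduct goes from 21.9% at 2.08 d to 22.5% at 15.0 d, against a scatter of 1 percentage point. So I describe each run by its plateau and not by its time. But theta at 15.0 d still has 54.4% of its substrate in neither adduct, so I doubt that a lack of substrate ends it. I expect the partner, the limiting reagent, to be used up, in theta and in this flask.

| setting | theta | gamma | delta | flask |
|---|---|---|---|---|
| substrate | 0.70 M | 1.1 M | 0.50 M | 0.50 M |
| partner | 1 M (fed, over 6.0 h) | 1 M (fed, over 6.0 h) | 0.50 M (fed, over 6.0 h) | 1.00 M (fed, over 6.0 h) |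
| remark | run made earlier; the fed solution adds 0.10 times the starting volume | run made earlier; the fed solution adds 0.10 times the starting volume | run made earlier; the fed solution adds 0.10 times the starting volume | the fed solution adds 0.10 times the starting volume |
| time |  |  |  | 15 d |

| run | time / d | bis adduct / % | mono adduct / % |
|---|---|---|---|
| theta | 1.25 | 28.7 | 15.0 |
| theta | 3.00 | 29.5 | 12.1 |
| theta | 6.00 | 29.9 | 12.7 |
| theta | 15.0 | 31.0 | 14.6 |
| gamma | 2.08 | 21.9 | 12.7 |
| gamma | 5.00 | 22.0 | 12.7 |
| gamma | 10.0 | 22.3 | 15.4 |
| gamma | 15.0 | 22.5 | 14.2 |
| delta | 4.00 | 21.9 | 15.1 |
| delta | 8.00 | 24.4 | 11.5 |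
| delta | 12.0 | 21.3 | 14.2 |
| delta | 15.0 | 21.4 | 12.8 |

(standard deviation of a reading: 1 percentage point)

- charges are per starting volume, the dose included; the dosed solution carries all of it
- what was read earlier has a scatter of 1 percentage point, one standard deviation
- the reaction counts as stopped when no species that holds the substrate changes by six tenths of a point or more over the second half of the time

- at 15 d, what has stopped the reaction, if anything has (it is still moving / the partner has run out first / all of the substrate has reacted)
- amount of bis adduct at 15 d, in percent of the substrate charged
- amount of mono adduct at 15 d, in percent of the substrate charged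

If the plateau follows the charges, the nearest runs are those with this flask's partner charge and feed. Theta and gamma have both, and they differ in c(substrate). So I carry one quantity, the plateau slope: the share of the charged substrate in bis adduct that the plateau loses per unit rise of c(substrate), with the partner charge held at 1.00 M. From their last readings it is 0.212 L mol⁻¹, resting on a gap of 8.5 points between two readings. Delta has 0.50 M of partner, so it stays off this line. Going from theta down to 0.50 M of substrate, I reckon 35.2% bis adduct. The last mono readings of theta and gamma differ by 0.4 points, against a scatter of 1 point, so I take their mean, 14.4%.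

The forecast says the partner has run out first, with 37.5% bis adduct and 12.5% mono adduct, on the ground "The partner is therefore gone".

The flask gives 35.6% bis adduct and 11.4% mono adduct: the partner has run out first, with 0% of it left at 15.0 d.

    substrate + partner → mono adduct + by-product (k = 0.110 L mol⁻¹ h⁻¹)
    partner + mono adduct → bis adduct + by-product (k = 0.510 L mol⁻¹ h⁻¹)
    partner + bis adduct → tris adduct + by-product (k = 0.0720 L mol⁻¹ h⁻¹)
    crystals ⇌ by-product, rate k4*(cs4 - [by-product]) while solid is left; crystals form when [by-product] > cs4 (solubility = 0.460 M, k = 1.20 h⁻¹)
    2 partner → homo dimer (k = 0.0880 L mol⁻¹ h⁻¹)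

My 35.2% stands beside that bis adduct, while my mono adduct of 14.4% stands above it. Going the other way from gamma with the slope 0.212 L mol⁻¹, I reckon 20.4% bis adduct for the neighbouring flask with 1.2 M of substrate. That flask holds 20.6% at 15 d.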